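Assumption: all intermediates that carry stereocentres are made racemic and carried as diastereomer mixtures, because both centres end as CH2 groups in the achiral target. Methoxyacetylene is prepared rather than bought because it is volatile and labile.

## Analysis of the target

CNP0260198.0 (19) is an achiral polyphenol built on a central benzene ring A that carries OMe at C1, OH at C3, a 4-hydroxybenzyl group at C4 and a 2-(2-hydroxyphenyl)ethyl chain at C5, with hydrogens at C2 and C6. Ring A is linked to a 4-hydroxyphenyl ring B through one CH2 (a diarylmethane) and to a 2-hydroxyphenyl ring C through CH2CH2 (a bibenzyl); there is no stereocentre and no fused ring. The sensitive groups are the three free phenols, which make the compound electron-rich, easily oxidised and liable to acid-induced Friedel–Crafts chemistry whenever a benzylic position is activated. The difficulty sits in ring A: the substituents at C3, C4 and C5 are contiguous, and the two meta oxygens must be told apart, with the free OH at C3 lying next to the benzyl group. The strategy rests on the fact that the CH2 on C4 and the chain carbon that bears ring C are both benzylic, so an oxygen bridging them (a pyran ring fused to C4–C5) can be removed without trace by hydrogenolysis. With that bridge in place ring A divides into three two-carbon units, C3–C4 and C5–C6 tied by the bridge and C1–C2 carrying the methoxy group, which is the pattern of an alkyne cyclotrimerisation.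

## Retrosynthetic reasoning

19 ⇒ 17. The last operation is reductive. An oxygen is put back between the benzylic carbon on C4 and the ring-C-bearing carbon of the C5 chain, and benzyl ethers are put on the phenols of rings B and C. This gives the isochromanol 17. The cut is made at these four C–O bonds because each is benzylic and therefore hydrogenolysable, while the aryl C–O bonds and the methyl ether are not. The forward step has to cleave all four, passing through the ring-opened carbinol 18.

17 ⇒ 15. The C3–O bond is traced back to a C3–Si bond in the arylsilane 15. Silicon survives the ring-forming step, where a free or protected oxygen on an alkyne would not, and its bulk is what directs that step. Because C1 already carries OMe when C3 becomes OH, the two oxygens are never in competition. The forward step is a fluoride-triggered Tamao–Fleming oxidation through the silanol 16.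

15 ⇒ 11 + 14. This is the central disconnection: C1–C6, C2–C3 and C4–C5 are cut, which turns ring A into three alkynes. C3–C4 and C5–C6 are the two alkynes of the ether-tethered 1,7-diyne 11 and C1–C2 is methoxyacetylene 14. The cut is placed here because the ether oxygen makes two of the three components intramolecular. One operation then forms ring A and the pyran ring, and the C4 and C5 substituents are placed by connectivity rather than by selectivity. The forward reaction has to control a single variable, the orientation in which 14 enters.

14 ⇒ 12. The ynol ether is traced to the chloroacetal 12 by double elimination via the acetylide 13, so that it can be made fresh and used cold.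

11 ⇒ 6 + 10. The ether is cut at the C–O bond of the propargylic carbon that carries ring B. That carbon is flanked by a 4-alkoxyaryl group and an alkyne and ionises readily, so the propargylic alcohol 6 serves as the electrophile and the homopropargylic alcohol 10 as the nucleophile. The forward reaction must favour the cross ether over self-condensation of 6.

6 ⇒ 3 + 4, and 3 ⇒ 1 + 2. The propargylic alcohol comes from addition of the acetylide 5, made from silylacetylene 3, to aldehyde 4; this brings in ring B with its benzylic carbon at the correct oxidation level. Silylacetylene 3 comes from chlorosilane 1 and the ethynyl Grignard reagent 2.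

10 ⇒ 7 + 8. The homopropargylic alcohol comes from Barbier propargylation of aldehyde 7 with bromide 8 through the allenylzinc species 9. This supplies ring C, the chain CH2 and the future C5–C6 unit.

## Alternatives that were turned down

Alternative 1: The disconnection cuts C1–C2 and C1–C6. C1 comes from carbon monoxide A3 and the other five ring carbons from the tertiary propargylic pivalate A2, a 3-acyloxy-1,4-enyne. In the forward key step the rhodium catalyst di-μ-chlorotetracarbonyldirhodium A4, of formula [Rh(CO)2Cl]2, shifts the ester from C4 to C3 and generates a rhodium carbene at C2. A3 inserts to give a dienyl ketene, and 6π-electrocyclisation with tautomerisation closes ring A as the resorcinol monopivalate A1.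
- For it: the two ring oxygens differ from the moment ring A forms (ester at C3, free phenol at C1), so methylation at C1 needs no selectivity. The C1 source is as cheap as any. The ring-forming reaction type is also closer to established practice than the key step chosen here; on that point this alternative is the stronger.
- Against it: A2 is a tertiary ester flanked by a benzyl group and a 1,1-disubstituted alkene. It has to be made by ethynylation of a polymerisable α-methylene ketone and acylation of a hindered tertiary alkoxide, and in the presence of A4 it can ionise or eliminate instead of undergoing the 1,2-acyloxy shift. Three operations follow A1 (O-methylation, ester removal, debenzylation) against two after 15, and the assembly of A2 is linear.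
- In its place the chosen route offers convergence from two aldehydes, a methyl ether that is present as ring A forms, and a tether that fixes which carbon bears which substituent.

Alternative 2: The disconnection cuts C3–C4 and C4–C5. C4 and the benzylic carbon come from the aryl methyl ketone A7, and C1, C2, C3, C5 and C6 from the 4-methoxy-2-pyranone A6, whose ring oxygen is exchanged for carbon. In the forward key step the lithium enolate A8 of A7 acylates at the lactone carbonyl of A6. The ring opens to a triketide-like chain, and aldol condensation of the doubly activated CH2 onto the liberated ketone closes ring A as the 2-hydroxybenzophenone A5.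
- For it: the methoxy group is present from the start and the C3 hydroxyl is born from the lactone carbonyl, so this route also avoids selective O-alkylation. A6 is one alkylation away from a commercial pyranone, and a single acidic hydrogenolysis of A5 would reduce the diaryl ketone and remove the benzyl ethers. On step count it is clearly shorter than the chosen route, and this is conceded.
- Against it: A6 has an acidic CH2 on C6 and an electrophilic C6 besides the lactone carbonyl, so A8 can be quenched by proton transfer or add in the conjugate sense. The acidic β-diketone that forms consumes a second equivalent of A8. The open chain can also close through oxygen to a 4-pyranone instead of through carbon. Each of these is a choice among sites of similar reactivity with nothing in the substrate to decide it.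
- In its place the chosen route concentrates its risk in one orientation, that of 14, fixes everything else by a covalent tether, and has a fallback that re-enters the same route.

Alternative 3: The disconnection cuts the bond from C5 to the first chain carbon and the lactone C–O bond. Ring A is bought as the benzoic acid A10 and ring C arrives as the styrene A11. In the forward key step the catalyst palladium diacetate A12, of formula Pd(OAc)2, palladates A10 at its only free ortho C–H under carboxylate direction. A11 inserts, and β-hydride elimination followed by oxidative C–O closure gives the isocoumarin A9. Addition of the aryl Grignard reagent A13 to the lactone and exhaustive acidic hydrogenation would complete the skeleton.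
- For it: the oxygen pattern of ring A is purchased, so no question about OMe versus OH arises. The acid has a single ortho C–H, the reaction class is established, and the sequence is short. On certainty of the oxygen pattern, on precedent and probably on step count this alternative is stronger than the chosen one.
- Against it: A10 is a 2,4-dialkoxybenzoic acid, the substrate type that loses CO2 most readily under the divalent palladium of A12 with the stoichiometric oxidant such couplings need, so decarboxylative palladation competes with C–H palladation. The electron-rich, ortho-substituted A11 can close in the 5-exo sense to a benzylidene phthalide or stop at the stilbene acid. The carboxyl carbon enters at the acid oxidation level, so A13 must add exactly once to an enol lactone that opens to a diketone, and two carbonyl groups must then be reduced to CH2.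
- In its place the chosen route brings the benzylic carbon in at the right oxidation level with ring B attached (from aldehyde 4), needs no oxidant, and forms both carbon substituents of ring A in the ring-forming step. What it gives up is the security of a purchased ring A.

Key step: step 6

## Route

Step 1
Reactants: 1 benzyl(chloro)dimethylsilane; 2 ethynylmagnesium bromide
Product: 3 benzyl(ethynyl)dimethylsilane
Conditions: 2 (1.3 equiv, 0.5 M in THF), THF, 0 °C → rt
Reagents that add atoms: none
Why: Nucleophilic substitution at silicon by an alkynyl Grignard reagent; the excess of 2 at low temperature suppresses double silylation of acetylene.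

Step 2
Reactants: 3 benzyl(ethynyl)dimethylsilane; 4 4-(benzyloxy)benzaldehyde
Product: 6 1-[4-(benzyloxy)phenyl]-3-[benzyl(dimethyl)silyl]prop-2-yn-1-ol (racemic), via lithium silylacetylide 5 (not isolated)
Conditions: n-BuLi, THF, −78 °C; then 4, −78 → 0 °C; aq. NH4Cl
Reagents that add atoms: none
Why: Deprotonation of the terminal alkyne gives acetylide 5, which adds 1,2 to the non-enolisable aldehyde (acetylide addition); the new carbinol centre is racemic and is erased in step 8.

Step 3
Reactants: 7 2-(benzyloxy)benzaldehyde; 8 propargyl bromide
Product: 10 1-[2-(benzyloxy)phenyl]but-3-yn-1-ol (racemic), via allenylzinc bromide 9 (not isolated)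
Conditions: Zn dust, THF, 0 °C → rt; aq. NH4Cl
Reagents that add atoms: none
Why: Barbier propargylation; 9 forms on the zinc surface and adds to 7 through a cyclic SE2' transition state, which gives the homopropargylic alcohol in preference to the allenyl carbinol. The carbinol centre is racemic and is erased in step 8.

Step 4
Reactants: 6 1-[4-(benzyloxy)phenyl]-3-[benzyl(dimethyl)silyl]prop-2-yn-1-ol; 10 1-[2-(benzyloxy)phenyl]but-3-yn-1-ol
Product: 11 benzyl{3-[4-(benzyloxy)phenyl]-3-({1-[2-(benzyloxy)phenyl]but-3-yn-1-yl}oxy)prop-1-yn-1-yl}dimethylsilane (mixture of diastereomers)
Conditions: FeCl3 (5 mol %), 10 (2 equiv), 4 Å MS, MeCN, 0 °C → rt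
Reagents that add atoms: none
Why: Acid-catalysed SN1 propargylic etherification; FeCl3 ionises 6 to a cation stabilised by the 4-benzyloxyphenyl ring and the alkyne, and 10 traps it at the benzylic carbon because the silyl group shields the alkyne terminus. The self-ether of 6 re-ionises under the conditions and is funnelled to 11 by the excess of 10 and the removal of water; no stereocontrol is needed.

Step 5
Reactants: 12 2-chloro-1,1-dimethoxyethane
Product: 14 methoxyacetylene (methoxyethyne), via sodium methoxyacetylide 13 (not isolated)
Conditions: NaNH2 (3 equiv), liq. NH3, −33 °C; then cold sat. aq. NaCl, −20 °C; distilled into cold ClCH2CH2Cl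
Reagents that add atoms: none
Why: Double base-induced elimination (methanol, then HCl) from the chloroacetal gives acetylide 13, the standard preparation of alkoxyacetylenes; mild protonation and distillation deliver the ynol ether, which is used at once as a cold solution.

Step 6
Reactants: 11 benzyl{3-[4-(benzyloxy)phenyl]-3-({1-[2-(benzyloxy)phenyl]but-3-yn-1-yl}oxy)prop-1-yn-1-yl}dimethylsilane; 14 methoxyacetylene
Product: 15 benzyl{1-[4-(benzyloxy)phenyl]-3-[2-(benzyloxy)phenyl]-6-methoxy-3,4-dihydro-1H-isochromen-8-yl}dimethylsilane (mixture of cis and trans diastereomers)
Conditions: Cp*RuCl(cod) (5–10 mol %), 14 (4 equiv, slow addition as cold solution), ClCH2CH2Cl, 0 °C → rt, sealed vessel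
Reagents that add atoms: none
Why: Proposed new method: the closest known reaction type is the Cp*RuCl(cod)-catalysed (2+2+2) cycloaddition of tethered diynes with terminal alkynes, which places the monoalkyne substituent meta to a substituted diyne terminus; an alkoxyacetylene partner and a bis-benzylic ether tether have not been shown in it. Mechanistically, loss of cod lets the Cp*RuCl fragment bind both alkynes of 11 and couple them oxidatively to a ruthenacyclopentadiene, which forms C4–C5 and closes the pyran ring by tether-enforced intramolecular coupling of the 1,7-diyne. Methoxyacetylene 14 then coordinates and inserts, and C–C reductive elimination from the seven-membered ruthenacycle forms C1–C6 and C2–C3, closing ring A as a benzene ring and releasing the catalyst. The step needs one selectivity, the orientation of 14: its methoxy-bearing carbon has to bond to the unsubstituted diyne terminus (future C6) so that OMe ends up meta to silicon. The benzyldimethylsilyl group and the Cp* ligand crowd the other metal-bound carbon, so the substituted end of the incoming alkyne is directed away from it, as it is for alkyl- and arylacetylenes in the known reaction. The silyl cap also slows self-trimerisation of 11 and prevents vinylidene formation at the propargylic-ether alkyne, so the volatile ynol ether can be fed slowly and in excess at low temperature. No stereocentre is formed; the two carbinol centres of 11 pass unchanged into 15 as a cis/trans mixture that converges in step 8.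

Step 7
Reactants: 15 benzyl{1-[4-(benzyloxy)phenyl]-3-[2-(benzyloxy)phenyl]-6-methoxy-3,4-dihydro-1H-isochromen-8-yl}dimethylsilane
Product: 17 1-[4-(benzyloxy)phenyl]-3-[2-(benzyloxy)phenyl]-6-methoxy-3,4-dihydro-1H-isochromen-8-ol (mixture of diastereomers), via arylsilanol 16 (not isolated)
Conditions: TBAF·3H2O, THF, 0 °C → rt; then KHCO3, 30 % H2O2, MeOH, rt → 45 °C
Reagents that add atoms: hydrogen peroxide, OO
Why: Tamao–Fleming oxidation of a benzyldimethylsilyl group; fluoride cleaves the Si–benzyl bond to give silanol 16, and peroxide attack at silicon with 1,2-aryl migration from silicon to oxygen and hydrolysis gives the phenol at the same carbon. Silicon sits meta to OMe, so ipso-protonation is not activated, and the benzyl ethers and the isochroman are inert to fluoride and basic peroxide.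

Step 8
Reactants: 17 1-[4-(benzyloxy)phenyl]-3-[2-(benzyloxy)phenyl]-6-methoxy-3,4-dihydro-1H-isochromen-8-ol
Product: 19 2-(4-hydroxybenzyl)-3-[2-(2-hydroxyphenyl)ethyl]-5-methoxyphenol (CNP0260198.0), via ring-opened benzylic alcohol 18 (not isolated)
Conditions: H2 (3 bar), Pd/C (10 %), AcOH–EtOAc, cat. HClO4, rt → 50 °C
Reagents that add atoms: none
Why: Hydrogenolysis over Pd/C; the two O-benzyl ethers and the doubly benzylic C–O bond of the isochroman cleave first to give 18, and acid then activates the remaining secondary benzylic alcohol (through the ortho-hydroxybenzyl cation or the stilbene) for reduction to CH2. All four C–O bonds removed are benzylic; the aryl C–O bonds and the methyl ether are untouched, and both stereocentres vanish.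

## Compound list

1 | benzyl(chloro)dimethylsilane | C[Si](C)(Cl)Cc1ccccc1 | starting material
2 | ethynylmagnesium bromide | C#C[Mg]Br | starting material
3 | benzyl(ethynyl)dimethylsilane | C#C[Si](C)(C)Cc1ccccc1 | intermediate
4 | 4-(benzyloxy)benzaldehyde | O=Cc1ccc(OCc2ccccc2)cc1 | starting material
5 | lithium [benzyl(dimethyl)silyl]acetylide (not isolated) | [Li]C#C[Si](C)(C)Cc1ccccc1 | intermediate
6 | 1-[4-(benzyloxy)phenyl]-3-[benzyl(dimethyl)silyl]prop-2-yn-1-ol (racemic) | OC(C#C[Si](C)(C)Cc1ccccc1)c1ccc(OCc2ccccc2)cc1 | intermediate
7 | 2-(benzyloxy)benzaldehyde | O=Cc1ccccc1OCc1ccccc1 | starting material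
8 | propargyl bromide (3-bromoprop-1-yne) | C#CCBr | starting material
9 | allenylzinc bromide (not isolated) | C=C=C[Zn]Br | intermediate
10 | 1-[2-(benzyloxy)phenyl]but-3-yn-1-ol (racemic) | C#CCC(O)c1ccccc1OCc1ccccc1 | intermediate
11 | benzyl{3-[4-(benzyloxy)phenyl]-3-({1-[2-(benzyloxy)phenyl]but-3-yn-1-yl}oxy)prop-1-yn-1-yl}dimethylsilane (mixture of diastereomers) | C#CCC(OC(C#C[Si](C)(C)Cc1ccccc1)c1ccc(OCc2ccccc2)cc1)c1ccccc1OCc1ccccc1 | intermediate
12 | 2-chloro-1,1-dimethoxyethane | COC(CCl)OC | starting material
13 | sodium methoxyacetylide (not isolated) | COC#C[Na] | intermediate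
14 | methoxyacetylene | COC#C | intermediate
15 | benzyl{1-[4-(benzyloxy)phenyl]-3-[2-(benzyloxy)phenyl]-6-methoxy-3,4-dihydro-1H-isochromen-8-yl}dimethylsilane (mixture of diastereomers) | COc1cc([Si](C)(C)Cc2ccccc2)c2c(c1)CC(c1ccccc1OCc1ccccc1)OC2c1ccc(OCc2ccccc2)cc1 | intermediate
16 | {1-[4-(benzyloxy)phenyl]-3-[2-(benzyloxy)phenyl]-6-methoxy-3,4-dihydro-1H-isochromen-8-yl}dimethylsilanol (not isolated, mixture of diastereomers) | COc1cc([Si](C)(C)O)c2c(c1)CC(c1ccccc1OCc1ccccc1)OC2c1ccc(OCc2ccccc2)cc1 | intermediate
17 | 1-[4-(benzyloxy)phenyl]-3-[2-(benzyloxy)phenyl]-6-methoxy-3,4-dihydro-1H-isochromen-8-ol (mixture of diastereomers) | COc1cc(O)c2c(c1)CC(c1ccccc1OCc1ccccc1)OC2c1ccc(OCc2ccccc2)cc1 | intermediate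
18 | 2-(4-hydroxybenzyl)-3-[2-hydroxy-2-(2-hydroxyphenyl)ethyl]-5-methoxyphenol (not isolated, racemic) | COc1cc(O)c(Cc2ccc(O)cc2)c(CC(O)c2ccccc2O)c1 | intermediate
19 | 2-(4-hydroxybenzyl)-3-[2-(2-hydroxyphenyl)ethyl]-5-methoxyphenol (CNP0260198.0) | COc1cc(O)c(Cc2ccc(O)cc2)c(CCc2ccccc2O)c1 | target

## Step count and risk

Total step count: 8. Longest linear sequence: 6 steps (steps 1, 2, 4, 6, 7, 8); steps 3 and 5 are one-step branches.

Step 6 (key step, proposed new method).
- What may go wrong: insertion of the ynol ether in the reverse orientation is the most likely failure. Methoxy is small, and the polarisation of the ynol ether (nucleophilic CH terminus) may favour bonding of that terminus to the unhindered metallacycle carbon, which would place OMe next to silicon. Oligomerisation of the electron-rich alkyne at ruthenium, and slow oxidative cyclisation of a 1,7-diyne with one silylated terminus and a crowded tether, could also drain the catalyst.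
- Fallback with known chemistry, setting out from 11 and returning at 15: the diyne is cyclised under the same Cp*RuCl(cod) catalysis with 2-ethynyl-4,4,5,5-tetramethyl-1,3,2-dioxaborolane. This is a bulky, electron-poor terminal alkyne of a class established in diyne cyclotrimerisation, for which steric control alone dictates the meta product. It gives 2-{8-[benzyl(dimethyl)silyl]-1-[4-(benzyloxy)phenyl]-3-[2-(benzyloxy)phenyl]-3,4-dihydro-1H-isochromen-6-yl}-4,4,5,5-tetramethyl-1,3,2-dioxaborolane F1. Oxidation of the C–B bond with NaBO3·4H2O in THF–water, which leaves the fluoride-gated silyl group alone, gives 8-[benzyl(dimethyl)silyl]-1-[4-(benzyloxy)phenyl]-3-[2-(benzyloxy)phenyl]-3,4-dihydro-1H-isochromen-6-ol F2. This is the only free phenol in the molecule, and methylation with MeI and K2CO3 in acetone gives 15.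

Step 4.
- What may go wrong: the ionisation is reversible and the cation is long-lived, so self-etherification of 6, Friedel–Crafts alkylation of a benzyloxyarene ring, or Meyer–Schuster-type hydration may compete with capture by the hindered secondary alcohol 10.
- Fallback, setting out from 6 and returning at 11: 6 is converted with Cl3CCN and catalytic DBU in CH2Cl2 at 0 °C into 1-[4-(benzyloxy)phenyl]-3-[benzyl(dimethyl)silyl]prop-2-yn-1-yl 2,2,2-trichloroethanimidate F3. F3 is coupled with 10 (1.2 equiv) under catalytic TMSOTf in CH2Cl2 at −78 °C. The leaving group is now irreversible and no water is formed, so the coupling is kinetic and gives 11.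

Step 7.
- What may go wrong: protodesilylation in place of oxidation, or incomplete cleavage of the Si–benzyl bond, because the silicon is crowded by the neighbouring aryl-bearing carbon of the rigid isochroman.
- Fallback, setting out from 15 and returning at 19: the order of the last two steps is reversed. Acidic hydrogenolysis of 15 (H2, Pd/C, AcOH–EtOAc, cat. HClO4) opens the isochroman and removes the O-benzyl groups while leaving the Si–C bonds. It gives 4-({2-[benzyl(dimethyl)silyl]-6-[2-(2-hydroxyphenyl)ethyl]-4-methoxyphenyl}methyl)phenol F4, in which the silicon is flanked only by a freely rotating benzyl group. Tamao–Fleming oxidation of F4 (TBAF, then KHCO3, H2O2, MeOH) then gives 19 directly.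

Step 8.
- What may go wrong: stalling at the secondary benzylic alcohol 18, or acid-induced Friedel–Crafts self-condensation of the benzylic cations with the electron-rich phenol rings before hydrogen is delivered.
- Fallback, setting out from 17 and returning at 19: ionic hydrogenation with Et3SiH and CF3CO2H in CH2Cl2 (0 °C → rt) reduces both benzylic C–O bonds of the isochroman by hydride capture of the cations in the presence of excess silane. It gives 2-[4-(benzyloxy)benzyl]-3-{2-[2-(benzyloxy)phenyl]ethyl}-5-methoxyphenol F5. Neutral hydrogenolysis (H2, Pd/C, EtOAc–MeOH, rt) then removes the two benzyl ethers and gives 19.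

## Further compounds

F1 | step 6 | 2-{8-[benzyl(dimethyl)silyl]-1-[4-(benzyloxy)phenyl]-3-[2-(benzyloxy)phenyl]-3,4-dihydro-1H-isochromen-6-yl}-4,4,5,5-tetramethyl-1,3,2-dioxaborolane (mixture of diastereomers) | CC1(C)OB(OC1(C)C)c1cc([Si](C)(C)Cc2ccccc2)c2c(c1)CC(c1ccccc1OCc1ccccc1)OC2c1ccc(OCc2ccccc2)cc1
F2 | step 6 | 8-[benzyl(dimethyl)silyl]-1-[4-(benzyloxy)phenyl]-3-[2-(benzyloxy)phenyl]-3,4-dihydro-1H-isochromen-6-ol (mixture of diastereomers) | Oc1cc([Si](C)(C)Cc2ccccc2)c2c(c1)CC(c1ccccc1OCc1ccccc1)OC2c1ccc(OCc2ccccc2)cc1
F3 | step 4 | 1-[4-(benzyloxy)phenyl]-3-[benzyl(dimethyl)silyl]prop-2-yn-1-yl 2,2,2-trichloroethanimidate (racemic) | N=C(OC(C#C[Si](C)(C)Cc1ccccc1)c1ccc(OCc2ccccc2)cc1)C(Cl)(Cl)Cl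
F4 | step 7 | 4-({2-[benzyl(dimethyl)silyl]-6-[2-(2-hydroxyphenyl)ethyl]-4-methoxyphenyl}methyl)phenol | COc1cc([Si](C)(C)Cc2ccccc2)c(Cc2ccc(O)cc2)c(CCc2ccccc2O)c1
F5 | step 8 | 2-[4-(benzyloxy)benzyl]-3-{2-[2-(benzyloxy)phenyl]ethyl}-5-methoxyphenol | COc1cc(O)c(Cc2ccc(OCc3ccccc3)cc2)c(CCc2ccccc2OCc2ccccc2)c1
A1 | alternative 1 | 2-[4-(benzyloxy)benzyl]-3-{2-[2-(benzyloxy)phenyl]ethyl}-5-hydroxyphenyl pivalate | CC(C)(C)C(=O)Oc1cc(O)cc(CCc2ccccc2OCc2ccccc2)c1Cc1ccc(OCc2ccccc2)cc1
A2 | alternative 1 | 3-[4-(benzyloxy)benzyl]-6-[2-(benzyloxy)phenyl]-4-methylidenehex-1-yn-3-yl pivalate (racemic) | C#CC(Cc1ccc(OCc2ccccc2)cc1)(OC(=O)C(C)(C)C)C(=C)CCc1ccccc1OCc1ccccc1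
A3 | alternative 1 | carbon monoxide | [C-]#[O+]
A4 | alternative 1 | di-μ-chlorotetracarbonyldirhodium, [Rh(CO)2Cl]2 | [C-]#[O+].[C-]#[O+].[C-]#[O+].[C-]#[O+].[Cl-].[Cl-].[Rh+].[Rh+]
A5 | alternative 2 | [4-(benzyloxy)phenyl](2-{2-[2-(benzyloxy)phenyl]ethyl}-6-hydroxy-4-methoxyphenyl)methanone | COc1cc(O)c(C(=O)c2ccc(OCc3ccccc3)cc2)c(CCc2ccccc2OCc2ccccc2)c1
A6 | alternative 2 | 6-{2-[2-(benzyloxy)phenyl]ethyl}-4-methoxy-2H-pyran-2-one | COc1cc(CCc2ccccc2OCc2ccccc2)oc(=O)c1
A7 | alternative 2 | 1-[4-(benzyloxy)phenyl]ethan-1-one | CC(=O)c1ccc(OCc2ccccc2)cc1
A8 | alternative 2 | lithium 1-[4-(benzyloxy)phenyl]ethen-1-olate | [Li]OC(=C)c1ccc(OCc2ccccc2)cc1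
A9 | alternative 3 | 8-(benzyloxy)-3-[2-(benzyloxy)phenyl]-6-methoxy-1H-isochromen-1-one | COc1cc(OCc2ccccc2)c2c(c1)C=C(c1ccccc1OCc1ccccc1)OC2=O
A10 | alternative 3 | 2-(benzyloxy)-4-methoxybenzoic acid | COc1ccc(C(=O)O)c(OCc2ccccc2)c1
A11 | alternative 3 | 1-(benzyloxy)-2-ethenylbenzene | C=Cc1ccccc1OCc1ccccc1
A12 | alternative 3 | palladium diacetate, Pd(OAc)2 | CC(=O)[O-].CC(=O)[O-].[Pd+2]
A13 | alternative 3 | [4-(benzyloxy)phenyl]magnesium bromide | Br[Mg]c1ccc(OCc2ccccc2)cc1
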